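The route rests on disconnecting the bond between C9, the O–CH carbon of the tetrahydrofuran ring that carries the C8 chain, and C10, the ring-fusion carbon next to the acetoxy carbon C11. This O–C9–C10–C11(O) array is an aldol retron whose aldol oxygen is the tetrahydrofuran oxygen. In one operation a cyclohexenyl silyl enol ether (C10=C11–OSi) bearing the C2 silyl ether condenses with 3-methylbut-3-enal to an oxocarbenium ion that the enol silane captures: O–C9 and C9–C10 form, the cis-fused tetrahydrofuran closes, C9 and C10 are set and the C11 ketone appears. The precursor is a monocyclic Diels–Alder adduct; ring-closing metathesis (oxonene) and etherification (oxepane) finish the tetracycle.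

Key step: step 12

Remark: carbons are numbered as in asbestinanes (C1/C10 ring-fusion CH, C2 and C9 the two O–CH of the tetrahydrofuran, C3 the C(CH3)–O, C6=C7 the ring alkene, C11 CH–OAc, C12 CH–CH3, C14 the CH bearing C15, C16 the OCH2), and but-3-en-1-ylzinc bromide is taken as the commercial THF solution.

Step 1
Reactants: 1 but-2-yn-1-ol
Product: 3 (Z)-3-iodobut-2-en-1-ol, via cyclic alkenylaluminate 2 (not isolated)
Conditions: NaAlH2(OCH2CH2OMe)2, Et2O, 0 °C → rt; EtOAc; then I2, THF, −78 → 0 °C
Reagents that add atoms: iodine [I][I]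
Why: Hydroxyl-directed trans-hydroalumination puts aluminium on C3 in the five-membered alkoxyaluminate 2 and iodine replaces it with retention, which should give the (Z)-vinyl iodide (hydroalumination–iodination of a propargylic alcohol).

Step 2
Reactants: 3 (Z)-3-iodobut-2-en-1-ol; 4 but-3-en-1-ylzinc bromide
Product: 5 (Z)-3-methylhepta-2,6-dien-1-ol
Conditions: 4 (2.5 equiv), PdCl2(dppf) (5 mol %), THF, 0 → 50 °C
Reagents that add atoms: none
Why: Negishi coupling of the vinyl iodide with the alkylzinc halide keeps the (Z) geometry and tolerates the free hydroxyl when 4 is used in excess.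

Step 3
Reactants: 5 (Z)-3-methylhepta-2,6-dien-1-ol
Product: 6 [(2R,3S)-3-(but-3-en-1-yl)-3-methyloxiran-2-yl]methanol
Conditions: Ti(OiPr)4 (10 mol %), D-(−)-diethyl tartrate (12 mol %), t-BuOOH, 4 Å MS, CH2Cl2, −25 °C
Reagents that add atoms: tert-butyl hydroperoxide CC(C)(C)OO
Why: Sharpless asymmetric epoxidation, in which the Ti(OiPr)4/D-(−)-tartrate catalyst epoxidises only the allylic alkene and, for this (Z)-trisubstituted allylic alcohol, should deliver oxygen to the face that gives the (2R,3S)-epoxide.

Step 4
Reactants: 6 [(2R,3S)-3-(but-3-en-1-yl)-3-methyloxiran-2-yl]methanol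
Product: 8 (2S,3S)-3-methylhept-6-ene-1,2,3-triol, via terminal epoxide 7 (not isolated)
Conditions: NaOH (0.5 M), t-BuOH/H2O, 75 °C
Reagents that add atoms: water O
Why: Payne rearrangement (the C1 alkoxide opens the epoxide at C2 with inversion) followed by hydroxide attack at the primary carbon of 7 should give the triol with C2 inverted and C3 retained, which is the configuration needed at C2 and C3.

Step 5
Reactants: 8 (2S,3S)-3-methylhept-6-ene-1,2,3-triol
Product: 9 (2S,3S)-3-methyl-1,2,3-tris(triethylsilyloxy)hept-6-ene
Conditions: TESOTf (3.5 equiv), 2,6-lutidine, CH2Cl2, −78 → 0 °C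
Reagents that add atoms: triethylsilyl trifluoromethanesulfonate CC[Si](CC)(CC)OS(=O)(=O)C(F)(F)F
Why: The silyl triflate silylates all three hydroxyls, including the tertiary one, which has to stay masked until the oxepane closure.

Step 6
Reactants: 9 (2S,3S)-3-methyl-1,2,3-tris(triethylsilyloxy)hept-6-ene
Product: 10 (2R,3S)-3-methyl-2,3-bis(triethylsilyloxy)hept-6-enal
Conditions: (COCl)2, DMSO, CH2Cl2, −78 → −30 °C; Et3N, −78 °C → rt
Reagents that add atoms: none
Why: Under Swern conditions a primary triethylsilyl ether is cleaved and oxidised in the flask while the secondary and tertiary silyl ethers survive, which should give the α-silyloxy aldehyde without epimerisation.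

Step 7
Reactants: 10 (2R,3S)-3-methyl-2,3-bis(triethylsilyloxy)hept-6-enal; 11 diethyl (2-oxobutyl)phosphonate
Product: 12 (4E,6S,7S)-7-methyl-6,7-bis(triethylsilyloxy)undeca-4,10-dien-3-one
Conditions: LiCl, i-Pr2NEt, MeCN, rt
Reagents that add atoms: none
Why: Horner–Wadsworth–Emmons olefination under Masamune–Roush conditions gives the (E)-enone and is mild enough for the α-silyloxy aldehyde.

Step 8
Reactants: 12 (4E,6S,7S)-7-methyl-6,7-bis(triethylsilyloxy)undeca-4,10-dien-3-one
Product: 13 (2Z,4E,6S,7S)-3-(tert-butyldimethylsilyloxy)-7-methyl-6,7-bis(triethylsilyloxy)undeca-2,4,10-triene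
Conditions: TBSOTf, Et3N, CH2Cl2, −78 → 0 °C
Reagents that add atoms: tert-butyldimethylsilyl trifluoromethanesulfonate CC(C)(C)[Si](C)(C)OS(=O)(=O)C(F)(F)F
Why: Soft enolisation on the ethyl side gives the cross-conjugated 2-silyloxy diene as the (Z)-enol ether, which places the future C12 methyl group on the outside of the diene.

Step 9
Reactants: 13 silyloxy diene; 14 but-3-en-2-one
Product: 16 trans methyl ketone (cyclohexene silyl enol ether with the C14 acetyl group trans to the C1 side chain), via endo cycloadduct 15 (not isolated)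
Conditions: 14 (5 equiv), BHT, toluene, 90 °C; then DBU, 60 °C
Reagents that add atoms: none
Why: Diels–Alder reaction in which the 2-silyloxy group directs the acetyl-bearing carbon para to itself (C14 next to C1), the two outside substituents of the diene end up cis (C12 methyl cis to the C1 side chain) and the enone approaches anti to the quaternary C3 group with the C2–O bond in the diene plane (inside-alkoxy rotamer, H2 on the attacked face), which sets C1 and C12 relative to C2, after which DBU epimerises C14 of the endo adduct 15 to the more stable trans ketone.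

Step 10
Reactants: 16 trans methyl ketone
Product: 17 isopropenyl cyclohexenyl silyl enol ether
Conditions: Ph3PCH3Br, KOt-Bu, THF, 0 °C → rt
Reagents that add atoms: methylenetriphenylphosphorane C=P(c1ccccc1)(c1ccccc1)c1ccccc1
Why: Wittig methylenation converts the methyl ketone into the isopropenyl group, C14 already being at its thermodynamic configuration and the silyl enol ether being inert to the ylide.

Step 11
Reactants: 18 3-methylbut-3-en-1-ol
Product: 19 3-methylbut-3-enal
Conditions: Dess–Martin periodinane, NaHCO3, CH2Cl2, 0 °C; cold filtered solution used at once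
Reagents that add atoms: none
Why: Dess–Martin oxidation under buffered conditions should give the β,γ-unsaturated aldehyde without migration of the double bond into conjugation.

Step 12
Reactants: 17 isopropenyl cyclohexenyl silyl enol ether; 19 3-methylbut-3-enal
Product: 21 cis-fused tetrahydrofuran ketone (C11 ketone), via oxocarbenium ion 20 (not isolated)
Conditions: 19 (3 equiv), TMSOTf (0.2 equiv), 2,6-di-tert-butyl-4-methylpyridine, CH2Cl2, −78 °C; NaHCO3
Reagents that add atoms: none
Why: TMSOTf silylates aldehyde 19, the C2 triethylsilyl ether of 17 adds to it, and the mixed silyl acetal ionises to the (E)-oxocarbenium ion 20, whose carbon C9 is attacked by C10 of the silyl enol ether; loss of the silyl group from the resulting silyloxycarbenium ion gives the C11 ketone and regenerates a silyl triflate. The closest known reaction type is the silyl triflate-mediated condensation of a silyl ether with an aldehyde followed by intramolecular capture of the oxocarbenium ion by a π-nucleophile (silyl-modified Sakurai and Prins cyclisations), here terminated as an intramolecular Mukaiyama aldol addition, as in known syntheses of 3-acyl tetrahydrofurans from γ-oxygenated enol derivatives. The tetrahydrofuran ring (O, C2, C1, C10, C9) closes in a 5-(enolexo)-endo-trig mode, which is usual for oxocarbenium ions. C10 is controlled by the tether, since C9 can reach C10 only on the face of the C1–C2 bond (cis ring fusion), and C9 by the (E)-oxocarbenium geometry in an envelope that keeps the C3 group on C2 and the C8 chain on C9 pseudo-equatorial (2,5-cis, both on the face away from the cyclohexane). The step needs intramolecular capture to beat intermolecular Mukaiyama aldol addition, which is secured because catalytic TMSOTf at −78 °C does not activate a free aldehyde towards an enol silane whereas silyl ethers condense with it, while the hindered tertiary C3 silyl ether cannot compete and the isopropenyl group could only close a seven-membered ring. C12, next to the new ketone, should keep its configuration under these non-basic conditions.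

Step 13
Reactants: 21 cis-fused tetrahydrofuran ketone
Product: 23 C11 acetate, via lithium alkoxide 22 (not isolated)
Conditions: LiBH(s-Bu)3, THF, −78 °C; then Ac2O, DMAP (cat.), −78 °C → rt
Reagents that add atoms: acetic anhydride CC(=O)OC(C)=O
Why: The hydride should attack the C11 ketone from the convex face that carries H1, H10 and H12, away from the C10–C9 bond and the C12 methyl group, so that the oxygen of alkoxide 22 is cis to both, and the alkoxide is acetylated in the same flask.

Step 14
Reactants: 23 C11 acetate
Product: 24 oxonene (C6=C7 ring alkene, C3 silyl ether)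
Conditions: second-generation Grubbs catalyst RuCl2(=CHPh)(H2IMes)(PCy3) (10 mol %), toluene (2 mM), 80 °C
Reagents that add atoms: none
Why: Ring-closing metathesis starts at the monosubstituted C6 vinyl group and closes on the methallyl alkene, the tetrahydrofuran holding both chains on one face, the nine-membered ring enforcing the (Z)-trisubstituted alkene and the α-branched isopropenyl group being a poor metathesis partner.

Step 15
Reactants: 24 oxonene
Product: 25 tertiary alcohol
Conditions: HF·pyridine, pyridine, THF, 0 °C → rt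
Reagents that add atoms: none
Why: Fluoride cleaves the tertiary triethylsilyl ether while the acetate and the alkenes are inert.

Step 16
Reactants: 25 tertiary alcohol
Product: 27 C16,C3 diol, via B-alkyl-9-BBN 26 (not isolated)
Conditions: 9-BBN (3 equiv), THF, 0 °C → rt; then pH 7 buffer, 30% H2O2, 0 °C → rt
Reagents that add atoms: hydrogen peroxide OO
Why: 9-BBN adds to the 1,1-disubstituted isopropenyl alkene much faster than to the trisubstituted ring alkene and, in the rotamer with H14 eclipsing the C15=C16 bond (minimal 1,3-allylic strain), should approach from the side of C13, away from the more substituted C1, which sets C15, while buffered peroxide oxidation with retention keeps the acetate.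

Step 17
Reactants: 27 C16,C3 diol
Product: 29 target CNP0177382.3, via primary triflate 28 (not isolated)
Conditions: Tf2O (1.1 equiv), 2,6-lutidine, CH2Cl2, −78 °C → rt
Reagents that add atoms: none
Why: The primary alcohol is triflated selectively and the tertiary C3 hydroxyl displaces the triflate in a 7-exo-tet Williamson-type closure, which should give the trans-fused oxepane without touching a stereocentre.

Compound list

1 | but-2-yn-1-ol | CC#CCO | starting material
2 | sodium 2,2-bis(2-methoxyethoxy)-3-methyl-2,5-dihydro-1,2-oxaaluminol-2-uide (cyclic alkenylaluminate) | CC1=CCO[Al-]1(OCCOC)OCCOC.[Na+] | intermediate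
3 | (Z)-3-iodobut-2-en-1-ol | C/C(I)=C/CO | intermediate
4 | but-3-en-1-ylzinc bromide | C=CCC[Zn]Br | starting material
5 | (Z)-3-methylhepta-2,6-dien-1-ol | C=CCC/C(C)=C\CO | intermediate
6 | [(2R,3S)-3-(but-3-en-1-yl)-3-methyloxiran-2-yl]methanol | OC[C@H]1O[C@@]1(C)CCC=C | intermediate
7 | (2S)-2-[(2S)-oxiran-2-yl]hex-5-en-2-ol | C1O[C@@H]1[C@@](C)(O)CCC=C | intermediate
8 | (2S,3S)-3-methylhept-6-ene-1,2,3-triol | OC[C@H](O)[C@@](C)(O)CCC=C | intermediate
9 | (2S,3S)-3-methyl-1,2,3-tris(triethylsilyloxy)hept-6-ene | CC[Si](CC)(CC)OC[C@H](O[Si](CC)(CC)CC)[C@@](C)(O[Si](CC)(CC)CC)CCC=C | intermediate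
10 | (2R,3S)-3-methyl-2,3-bis(triethylsilyloxy)hept-6-enal | O=C[C@H](O[Si](CC)(CC)CC)[C@@](C)(O[Si](CC)(CC)CC)CCC=C | intermediate
11 | diethyl (2-oxobutyl)phosphonate | CCC(=O)CP(=O)(OCC)OCC | starting material
12 | (4E,6S,7S)-7-methyl-6,7-bis(triethylsilyloxy)undeca-4,10-dien-3-one | CCC(=O)/C=C/[C@H](O[Si](CC)(CC)CC)[C@@](C)(O[Si](CC)(CC)CC)CCC=C | intermediate
13 | (2Z,4E,6S,7S)-3-(tert-butyldimethylsilyloxy)-7-methyl-6,7-bis(triethylsilyloxy)undeca-2,4,10-triene | C/C=C(O[Si](C)(C)C(C)(C)C)/C=C/[C@H](O[Si](CC)(CC)CC)[C@@](C)(O[Si](CC)(CC)CC)CCC=C | intermediate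
14 | but-3-en-2-one | CC(=O)C=C | starting material
15 | endo cycloadduct: cyclohexene C10=C11 tert-butyldimethylsilyl enol ether with C12 methyl, C14 acetyl and the C1 side chain CH(OTES)–C(CH3)(OTES)–CH2CH2CH=CH2 all cis | CC(C)(C)[Si](C)(C)OC1=C[C@H]([C@H](C[C@H]1C)C(C)=O)[C@H](O[Si](CC)(CC)CC)[C@@](C)(O[Si](CC)(CC)CC)CCC=C | intermediate
16 | trans methyl ketone: C14 epimer of 15, acetyl trans to the C1 side chain, C12 methyl cis to it | CC(C)(C)[Si](C)(C)OC1=C[C@H]([C@@H](C[C@H]1C)C(C)=O)[C@H](O[Si](CC)(CC)CC)[C@@](C)(O[Si](CC)(CC)CC)CCC=C | intermediate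
17 | isopropenyl cyclohexenyl silyl enol ether: 16 with C(CH3)=CH2 in place of acetyl | CC(C)(C)[Si](C)(C)OC1=C[C@H]([C@@H](C[C@H]1C)C(C)=C)[C@H](O[Si](CC)(CC)CC)[C@@](C)(O[Si](CC)(CC)CC)CCC=C | intermediate
18 | 3-methylbut-3-en-1-ol | CC(=C)CCO | starting material
19 | 3-methylbut-3-enal | CC(=C)CC=O | intermediate
20 | (E)-oxocarbenium triflate: 17 with C2–O+=C9H–CH2C(CH3)=CH2 in place of the C2 silyl ether | CC(C)(C)[Si](C)(C)OC1=C[C@H]([C@@H](C[C@H]1C)C(C)=C)[C@H](/[O+]=C/CC(C)=C)[C@@](C)(O[Si](CC)(CC)CC)CCC=C.[O-]S(=O)(=O)C(F)(F)F | intermediate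
21 | cis-fused hexahydroisobenzofuran-4-one: C11 ketone, C12 methyl, C14 isopropenyl, C9 methallyl cis to the C3 group across the ring oxygen, C3 bearing CH3, OTES and but-3-enyl | O=C1[C@@H]2[C@H]([C@@H](C[C@H]1C)C(C)=C)[C@H](O[C@H]2CC(C)=C)[C@@](C)(O[Si](CC)(CC)CC)CCC=C | intermediate
22 | lithium C11 alkoxide of reduced 21 (O cis to C9 and to the C12 methyl) | [Li+].[O-][C@H]1[C@@H]2[C@H]([C@@H](C[C@H]1C)C(C)=C)[C@H](O[C@H]2CC(C)=C)[C@@](C)(O[Si](CC)(CC)CC)CCC=C | intermediate
23 | C11 acetate of the bicyclic triene | CC(=O)O[C@H]1[C@@H]2[C@H]([C@@H](C[C@H]1C)C(C)=C)[C@H](O[C@H]2CC(C)=C)[C@@](C)(O[Si](CC)(CC)CC)CCC=C | intermediate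
24 | tricyclic oxonene: (Z)-C6=C7 ring alkene, C3 OTES, C14 isopropenyl, C11 acetate | CC(=O)O[C@H]1[C@@H]2[C@H]([C@@H](C[C@H]1C)C(C)=C)[C@@H]3O[C@H]2C/C(C)=C\CC[C@]3(C)O[Si](CC)(CC)CC | intermediate
25 | tricyclic oxonene with free C3 hydroxyl | CC(=O)O[C@H]1[C@@H]2[C@H]([C@@H](C[C@H]1C)C(C)=C)[C@@H]3O[C@H]2C/C(C)=C\CC[C@]3(C)O | intermediate
26 | C16 B-alkyl-9-borabicyclo[3.3.1]nonane of 25 | CC(=O)O[C@H]1[C@@H]2[C@H]([C@@H](C[C@H]1C)[C@@H](C)CB4C5CCCC4CCC5)[C@@H]3O[C@H]2C/C(C)=C\CC[C@]3(C)O | intermediate
27 | diol: C16 primary alcohol (C15 R), C3 tertiary alcohol | CC(=O)O[C@H]1[C@@H]2[C@H]([C@@H](C[C@H]1C)[C@@H](C)CO)[C@@H]3O[C@H]2C/C(C)=C\CC[C@]3(C)O | intermediate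
28 | C16 trifluoromethanesulfonate of 27 | CC(=O)O[C@H]1[C@@H]2[C@H]([C@@H](C[C@H]1C)[C@@H](C)COS(=O)(=O)C(F)(F)F)[C@@H]3O[C@H]2C/C(C)=C\CC[C@]3(C)O | intermediate
29 | target CNP0177382.3 (asbestinane tetracycle with C11 acetate, C3–O–C16 oxepane, (Z)-C6=C7) | CC(=O)O[C@H]1[C@@H]2[C@@H]3[C@@H](C[C@H]1C)[C@@H](C)CO[C@@]1(C)CC/C=C(/C)C[C@@H]2O[C@@H]31 | target

Total steps: 17. Longest linear sequence: 16 (steps 1–10 and 12–17; step 11 is a one-step branch).

Steps most likely to fail

Step 12 (key step). The silyl enol ether may add to the activated aldehyde between molecules before the mixed acetal has formed, the enol ether may be protodesilylated by adventitious triflic acid, or the double bond of the aldehyde may migrate into conjugation. The fallback sets out from 17. Buffered HF·pyridine (pyridine, THF, 0 °C) should remove the enol silyl group and the secondary triethylsilyl group but leave the hindered tertiary one, giving γ-hydroxy ketone F1. F1 and 19 with BF3·OEt2 (CH2Cl2, −78 → −20 °C) form the hemiacetal, which ionises to the same type of oxocarbenium ion and is captured by the boron-bound enol of the C11 ketone (acid-mediated oxocarbenium–enol cyclisation of the Maitland–Japp type; only the C10 enol can close a five-membered ring). The route is rejoined at 21. No enol silane is present, so the intermolecular Mukaiyama pathway is removed; C12 would have to be checked for epimerisation.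

Step 9. Facial selectivity may be low because the rotamer with the C2 silyloxy group on the attacked face competes, or the hindered diene may react so slowly that the enone polymerises. The fallback sets out from 13 and uses reagent control. (R)-4-Benzyloxazolidin-2-one is acylated (n-BuLi, acryloyl chloride, THF, −78 °C) to (R)-3-acryloyl-4-benzyloxazolidin-2-one F2. 13 and F2 with Me2AlCl (CH2Cl2, −78 °C) should give the endo imide adduct F3: the benzyl group of the chelated dienophile shields one face, so that C14 and, through the endo transition state, C1 and C12 are set by the auxiliary. Me(MeO)NH·HCl/AlMe3 gives the Weinreb amide F4, and MeMgBr then gives the cis methyl ketone 15, which DBU converts as in step 9. The route is rejoined at 16.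

Step 14. Once the catalyst has loaded on the C6 vinyl group it may close onto the nearby isopropenyl group (eight-membered carbocycle) instead of the methallyl group, or the nine-membered ring may close so slowly that oligomers form. The fallback sets out from 16 and carries the future isopropenyl group as a metathesis-inert enol triflate. KN(SiMe3)2 and PhNTf2 (THF, −78 °C) give the enol triflate F5 by kinetic deprotonation of the methyl group. The conditions of steps 12, 13 and 14 then give the tricyclic ketone triflate F6, the acetate triflate F7 and the oxonene triflate F8; the electron-poor triflyloxy alkene should not take part in metathesis. MeZnCl with Pd(PPh3)4 (THF, 50 °C) replaces the triflate by methyl (Negishi coupling), and the route is rejoined at 24.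

Further compounds

F1 | step 12 | γ-hydroxy ketone: cyclohexanone (C11) with C12 methyl, C14 isopropenyl and C1 side chain CH(OH)–C(CH3)(OTES)–CH2CH2CH=CH2 | O=C1C[C@H]([C@@H](C[C@H]1C)C(C)=C)[C@H](O)[C@@](C)(O[Si](CC)(CC)CC)CCC=C
F2 | step 9 | (R)-3-acryloyl-4-benzyloxazolidin-2-one | C=CC(=O)N1[C@H](Cc2ccccc2)COC1=O
F3 | step 9 | endo imide adduct: 15 with the (R)-4-benzyl-2-oxooxazolidine-3-carbonyl group in place of acetyl | CC(C)(C)[Si](C)(C)OC1=C[C@H]([C@H](C[C@H]1C)C(=O)N2[C@H](Cc3ccccc3)COC2=O)[C@H](O[Si](CC)(CC)CC)[C@@](C)(O[Si](CC)(CC)CC)CCC=C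
F4 | step 9 | Weinreb amide: 15 with C(=O)N(CH3)OCH3 in place of acetyl | CC(C)(C)[Si](C)(C)OC1=C[C@H]([C@H](C[C@H]1C)C(=O)N(C)OC)[C@H](O[Si](CC)(CC)CC)[C@@](C)(O[Si](CC)(CC)CC)CCC=C
F5 | step 14 | enol triflate: 16 with C(=CH2)OTf in place of acetyl | CC(C)(C)[Si](C)(C)OC1=C[C@H]([C@@H](C[C@H]1C)C(=C)OS(=O)(=O)C(F)(F)F)[C@H](O[Si](CC)(CC)CC)[C@@](C)(O[Si](CC)(CC)CC)CCC=C
F6 | step 14 | tricyclic ketone triflate: 21 with C(=CH2)OTf in place of isopropenyl | O=C1[C@@H]2[C@H]([C@@H](C[C@H]1C)C(=C)OS(=O)(=O)C(F)(F)F)[C@H](O[C@H]2CC(C)=C)[C@@](C)(O[Si](CC)(CC)CC)CCC=C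
F7 | step 14 | acetate triflate: 23 with C(=CH2)OTf in place of isopropenyl | CC(=O)O[C@H]1[C@@H]2[C@H]([C@@H](C[C@H]1C)C(=C)OS(=O)(=O)C(F)(F)F)[C@H](O[C@H]2CC(C)=C)[C@@](C)(O[Si](CC)(CC)CC)CCC=C
F8 | step 14 | oxonene triflate: 24 with C(=CH2)OTf in place of isopropenyl | CC(=O)O[C@H]1[C@@H]2[C@H]([C@@H](C[C@H]1C)C(=C)OS(=O)(=O)C(F)(F)F)[C@@H]3O[C@H]2C/C(C)=C\CC[C@]3(C)O[Si](CC)(CC)CC
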